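The pyrrole ring is cut at N1–C7a and C3–C3a, so the benzo ring becomes 3,5-dibromobenzyne and N1–C2–C3 an N-tosylglycine ester. The feature exploited lies in the benzo ring: N1 sits on C7a, C3 on the neighbouring C3a, and the bromines occupy C4 (directly beside C3a) and C6. A benzyne carrying bromine next to one reactive carbon delivers exactly this when nitrogen attacks the far carbon. One operation makes both bonds and the five-membered ring, giving a 4,6-dibromo-N-tosylindolin-3-one. The precursors are an ortho-silylaryl triflate from 2,4,6-tribromophenol and methyl N-tosylglycinate. Thiol condensation, detosylation and C2 bromination finish the synthesis.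

Key step: step 4

Remark: the target is achiral, so no configuration has to be set; the annulation product is drawn as the keto tautomer that N-sulfonyl indoxyls adopt.

Step 1
Reactants: 1 2,4,6-tribromophenol
Product: 2 trimethyl(2,4,6-tribromophenoxy)silane
Conditions: HN(SiMe3)2 (0.7 equiv), THF, reflux; volatiles removed in vacuo, crude used directly
Reagents that add atoms: hexamethyldisilazane, C[Si](C)(C)N[Si](C)(C)C
Why: O-silylation of an acidic phenol by a silazane is driven to completion by loss of ammonia and should leave a silyl ether clean enough to use without purification.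

Step 2
Reactants: 2 trimethyl(2,4,6-tribromophenoxy)silane
Product: 5 2,4-dibromo-6-(trimethylsilyl)phenyl trifluoromethanesulfonate, via aryllithium 3 (not isolated), via lithium silylphenoxide 4 (not isolated)
Conditions: n-BuLi (1.05 equiv), THF, −100 → −80 °C; then Tf2O (1.2 equiv), −100 °C → rt
Reagents that add atoms: trifluoromethanesulfonic anhydride, O=S(=O)(OS(=O)(=O)C(F)(F)F)C(F)(F)F
Why: Bromine–lithium exchange should be fastest at a bromine ortho to the silyloxy group (inductive activation and O–Li coordination; the two ortho bromines are equivalent), the aryllithium then undergoes 1,3 O→C silyl migration (retro-Brook rearrangement), and the lithium phenoxide is O-triflated in the same flask.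

Step 3
Reactants: 6 glycine methyl ester hydrochloride; 7 4-methylbenzenesulfonyl chloride
Product: 8 methyl N-(4-methylphenylsulfonyl)glycinate
Conditions: Et3N (2.2 equiv), CH2Cl2, 0 °C → rt
Reagents that add atoms: none
Why: N-sulfonylation of a primary amine freed from its salt by a sulfonyl chloride is a routine sulfonamide formation, and the product should crystallise.

Step 4
Reactants: 5 2,4-dibromo-6-(trimethylsilyl)phenyl trifluoromethanesulfonate; 8 methyl N-(4-methylphenylsulfonyl)glycinate
Product: 11 4,6-dibromo-1-(4-methylphenylsulfonyl)indolin-3-one, via 3,5-dibromobenzyne 9 (not isolated), via aryl anion 10 (not isolated)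
Conditions: CsF (3 equiv), MeCN, rt, N2; 5 added over 4 h to 8 (2 equiv); NH4Cl quench
Reagents that add atoms: none
Why: Fluoride attack at silicon triggers 1,2-elimination of triflate from 5 and liberates aryne 9; the sulfonamide anion of 8 bonds through nitrogen to the aryne terminus that has no bromine neighbour (N1–C7a), and carbanion 10, now lying between the new C–N bond and bromine, adds to the pendant ester and ejects methoxide (C3–C3a). The closest known reaction type is the fluoride-induced annulation of ortho-silylaryl triflates with N-sulfonyl α-amino esters to N-sulfonylindolin-3-ones, an aryne N-arylation followed by anionic acyl substitution. The five-membered ring closes in the 5-exo-trig mode by attack of the aryl carbanion on the ester carbonyl. No stereocentre is created. The selectivity required is the orientation of N-addition to the unsymmetrical aryne; it is secured by the C–Br bond next to one terminus, whose inductive pull and distortion of the triple bond make the remote terminus the electrophilic one and stabilise the charge building up beside bromine, so the 4,6- and not the 5,7-dibromo isomer should form. Excess 8 and slow release of 9 should keep the enolisable product from consuming aryne, and ring closure at room temperature is expected to outpace loss of bromide from the ortho-bromoaryl anion.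

Step 5
Reactants: 11 4,6-dibromo-1-(4-methylphenylsulfonyl)indolin-3-one; 12 methanethiol
Product: 13 4,6-dibromo-3-(methylsulfanyl)-1-(4-methylphenylsulfonyl)-1H-indole
Conditions: MeSH (5 equiv, condensed), BF3·OEt2 (0.3 equiv), 4 Å MS, CH2Cl2, −20 °C → rt, sealed tube
Reagents that add atoms: none
Why: Lewis-acid-promoted condensation of an enolisable ketone with a thiol (thioketalisation–elimination to a vinyl sulfide) should here be pulled through by aromatisation to the indole, while the N-tosyl group protects the product from acid-induced shift of the sulfanyl group from C3 to C2.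

Step 6
Reactants: 13 4,6-dibromo-3-(methylsulfanyl)-1-(4-methylphenylsulfonyl)-1H-indole
Product: 14 4,6-dibromo-3-(methylsulfanyl)-1H-indole
Conditions: Cs2CO3 (3 equiv), THF/MeOH (2:1), rt
Reagents that add atoms: none
Why: Base-mediated N-desulfonylation, in which methoxide attacks sulfur and expels the indolide, should be fast because the two bromines make the indolide a good leaving group; the aryl bromides and the thioether are inert to these conditions.

Step 7
Reactants: 14 4,6-dibromo-3-(methylsulfanyl)-1H-indole
Product: 15 2,4,6-tribromo-3-(methylsulfanyl)-1H-indole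
Conditions: NBS (1.0 equiv), anhydrous CH2Cl2, −20 → 0 °C, dark
Reagents that add atoms: N-bromosuccinimide, O=C1CCC(=O)N1Br
Why: Electrophilic bromination of a 3-substituted indole should go to C2 (directly, or by attack at C3 and 1,2-shift of bromine), the only electron-rich C–H left because the benzo ring is deactivated by two bromines.

Compound list
1 | 2,4,6-tribromophenol | Oc1c(Br)cc(Br)cc1Br | starting material
2 | trimethyl(2,4,6-tribromophenoxy)silane | C[Si](C)(C)Oc1c(Br)cc(Br)cc1Br | intermediate
3 | [3,5-dibromo-2-(trimethylsilyloxy)phenyl]lithium (not isolated) | [Li]c1cc(Br)cc(Br)c1O[Si](C)(C)C | intermediate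
4 | lithium 2,4-dibromo-6-(trimethylsilyl)phenoxide (not isolated) | [Li+].[O-]c1c(Br)cc(Br)cc1[Si](C)(C)C | intermediate
5 | 2,4-dibromo-6-(trimethylsilyl)phenyl trifluoromethanesulfonate | C[Si](C)(C)c1cc(Br)cc(Br)c1OS(=O)(=O)C(F)(F)F | intermediate
6 | glycine methyl ester hydrochloride | Cl.NCC(=O)OC | starting material
7 | 4-methylbenzenesulfonyl chloride | Cc1ccc(cc1)S(=O)(=O)Cl | starting material
8 | methyl N-(4-methylphenylsulfonyl)glycinate | COC(=O)CNS(=O)(=O)c1ccc(C)cc1 | intermediate
9 | 3,5-dibromobenzyne (3,5-dibromo-1,2-didehydrobenzene, not isolated) | BrC1=CC(Br)=CC#C1 | intermediate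
10 | cesium 2,4-dibromo-6-[(2-methoxy-2-oxoethyl)(4-methylphenylsulfonyl)amino]benzen-1-ide (not isolated) | COC(=O)CN(C1=CC(Br)=CC(Br)=[C-]1)S(=O)(=O)c1ccc(C)cc1.[Cs+] | intermediate
11 | 4,6-dibromo-1-(4-methylphenylsulfonyl)indolin-3-one | Cc1ccc(cc1)S(=O)(=O)N1CC(=O)c2c(Br)cc(Br)cc21 | intermediate
12 | methanethiol | CS | starting material
13 | 4,6-dibromo-3-(methylsulfanyl)-1-(4-methylphenylsulfonyl)-1H-indole | CSc1cn(S(=O)(=O)c2ccc(C)cc2)c2cc(Br)cc(Br)c12 | intermediate
14 | 4,6-dibromo-3-(methylsulfanyl)-1H-indole | CSc1c[nH]c2cc(Br)cc(Br)c12 | intermediate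
15 | 2,4,6-tribromo-3-(methylsulfanyl)-1H-indole | CSc1c(Br)[nH]c2cc(Br)cc(Br)c12 | target

Total step count: 7. Longest linear sequence: 6 steps (steps 1, 2, 4, 5, 6 and 7); step 3 is a one-step side branch.

Steps most likely to fail

Step 4. The aryne may be intercepted by the enolate of the indolinone already formed (arylation at C2 or on oxygen) instead of by the sulfonamide. The aryl anion may also be protonated before it acylates, or shed bromide. Fallback (Gassman indole synthesis, known chemistry), setting out from methanethiol 12 and rejoining at 14, so that steps 4 to 6 are bypassed: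
- 12 is deprotonated with NaOMe in MeOH and S-alkylated with 2-bromo-1,1-dimethoxyethane to give 1,1-dimethoxy-2-(methylsulfanyl)ethane F1.
- Commercial 3,5-dibromoaniline is N-chlorinated with tert-butyl hypochlorite (CH2Cl2, −70 °C) to 3,5-dibromo-N-chloroaniline F2. Addition of F1 in the same flask should give the azasulfonium salt [(3,5-dibromophenyl)amino](2,2-dimethoxyethyl)methylsulfonium chloride F3.
- Et3N deprotonates the S-methylene, and [2,3]-sigmatropic (Sommelet–Hauser) rearrangement into either of the two equivalent ortho positions, followed by rearomatisation, should give racemic 3,5-dibromo-2-[2,2-dimethoxy-1-(methylsulfanyl)ethyl]aniline F4.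
- Dilute HCl (Et2O/H2O, rt) unmasks the aldehyde, which condenses with the amine and aromatises with loss of two molecules of methanol to 14. The symmetry of the aniline fixes the bromines at C4 and C6.

Step 5. Addition of the thiol to a carbonyl wedged between the N-sulfonyl methylene and the peri C4–Br may be slow. Elimination after thioketalisation may also stay incomplete, or the Lewis acid may loosen the sulfonyl group. Fallback, setting out from 11 and rejoining at 14:
- NaBH4 (MeOH/THF, 0 °C) reduces 11 to racemic 4,6-dibromo-1-(4-methylphenylsulfonyl)indolin-3-ol F5.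
- Catalytic TsOH in toluene at 80 °C dehydrates it to 4,6-dibromo-1-(4-methylphenylsulfonyl)-1H-indole F6.
- Cs2CO3 in THF/MeOH removes the sulfonyl group to give 4,6-dibromo-1H-indole F7.
- Electrophilic sulfenylation at C3 with N-(methylsulfanyl)phthalimide and catalytic MgBr2 (DMAc, 90 °C) should give 14.

Step 2. Exchange at the para bromine or at two bromines, or attack of butyllithium at silicon, may compete with the ortho exchange. The O→C silyl shift may also be incomplete before triflation. Fallback, setting out from 1 and rejoining at 5, with a chelating group directing the exchange and an external silyl electrophile replacing the migration: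
- 1 is protected with chloromethyl methyl ether and iPr2NEt (CH2Cl2) as 1,3,5-tribromo-2-(methoxymethoxy)benzene F8.
- n-BuLi (Et2O, −78 °C) performs a chelation-directed ortho bromine–lithium exchange to [3,5-dibromo-2-(methoxymethoxy)phenyl]lithium F9, which is trapped with Me3SiCl as [3,5-dibromo-2-(methoxymethoxy)phenyl]trimethylsilane F10.
- Catalytic HCl in MeOH at rt removes the acetal to give 2,4-dibromo-6-(trimethylsilyl)phenol F11.
- Tf2O/pyridine (CH2Cl2, 0 °C) triflates it to 5.

Further compounds
F1 | step 4 | 1,1-dimethoxy-2-(methylsulfanyl)ethane | COC(CSC)OC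
F2 | step 4 | 3,5-dibromo-N-chloroaniline | ClNc1cc(Br)cc(Br)c1
F3 | step 4 | [(3,5-dibromophenyl)amino](2,2-dimethoxyethyl)methylsulfonium chloride | C[S+](CC(OC)OC)Nc1cc(Br)cc(Br)c1.[Cl-]
F4 | step 4 | 3,5-dibromo-2-[2,2-dimethoxy-1-(methylsulfanyl)ethyl]aniline (racemic) | COC(OC)C(SC)c1c(N)cc(Br)cc1Br
F5 | step 5 | 4,6-dibromo-1-(4-methylphenylsulfonyl)indolin-3-ol (racemic) | Cc1ccc(cc1)S(=O)(=O)N1CC(O)c2c(Br)cc(Br)cc21
F6 | step 5 | 4,6-dibromo-1-(4-methylphenylsulfonyl)-1H-indole | Cc1ccc(cc1)S(=O)(=O)n1ccc2c(Br)cc(Br)cc21
F7 | step 5 | 4,6-dibromo-1H-indole | Brc1cc(Br)c2cc[nH]c2c1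
F8 | step 2 | 1,3,5-tribromo-2-(methoxymethoxy)benzene | COCOc1c(Br)cc(Br)cc1Br
F9 | step 2 | [3,5-dibromo-2-(methoxymethoxy)phenyl]lithium | [Li]c1cc(Br)cc(Br)c1OCOC
F10 | step 2 | [3,5-dibromo-2-(methoxymethoxy)phenyl]trimethylsilane | COCOc1c(Br)cc(Br)cc1[Si](C)(C)C
F11 | step 2 | 2,4-dibromo-6-(trimethylsilyl)phenol | Oc1c(Br)cc(Br)cc1[Si](C)(C)C
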